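Ring B of the target carries its C6 oxygen para to C9, a tetrasubstituted C8=C9 alkene and the quaternary C10 beside it. This is the substitution pattern of a cycloadduct between a 2-alkoxydiene and a but-2-ynoate. The route therefore rests on an intermolecular Diels–Alder reaction that joins an enantiopure ring A diene (C10=C5–C6(OEt)=C7, with the C3 silyloxy and the C4 methyl/silyloxymethyl centres already in place) to methyl but-2-ynoate. One operation forms C7–C8 and C9–C10, closes ring B, sets the C10 quaternary stereocentre, and leaves C6 as a masked ketone and C11 as an ester for side-chain growth.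

Key step: step 7

Remarks on the chemistry
- Labdane atom labels are used in the discussion for every intermediate, the monocyclic ring A compounds included; the systematic names of the monocycles keep their own locants. Ring A = C1–C5 and C10, ring B = C5–C10, C17 on C8, C18 = 4α-methyl, C19 = 4β-CH2O, C20 on C10; α is the face opposite C20. TBS = tert-butyldimethylsilyl.
- The target is read as the normal-series labdane with 3α (axial) and 19 isovalerates, a 6β (axial) hydroxyl, 5α-H, 10β-methyl and a 13E alkene, i.e. (3R,4S,5R,6R,10S).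
- Assumption: the enzyme of step 2 is found by screening a commercial ketoreductase panel for the (2S,3R) product.

Step 1
Reactants: 1 2-methylcyclohexane-1,3-dione
Product: 2 2-(hydroxymethyl)-2-methylcyclohexane-1,3-dione
Conditions: 37% aq. HCHO, H2O, rt
Reagents that add atoms: formaldehyde, C=O
Why: Aldol-type hydroxymethylation, in which the acidic 1,3-dione enol adds to formaldehyde at C2 without added base, which limits retro-aldol loss of the new group.

Step 2
Reactants: 2 2-(hydroxymethyl)-2-methylcyclohexane-1,3-dione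
Product: 3 (2S,3R)-3-hydroxy-2-(hydroxymethyl)-2-methylcyclohexan-1-one
Conditions: (R)-selective ketoreductase, NADP+ (cat.), i-PrOH, phosphate buffer pH 7, 30 °C
Reagents that add atoms: none
Why: Enzymatic desymmetrising monoreduction of a prochiral 2,2-disubstituted cyclohexane-1,3-dione, in which the enzyme reduces one enantiotopic carbonyl on one face and so sets C3 (R) and, with it, the quaternary C4 (S), the new hydroxyl lying trans to the hydroxymethyl group.

Step 3
Reactants: 3 (2S,3R)-3-hydroxy-2-(hydroxymethyl)-2-methylcyclohexan-1-one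
Product: 4 (2S,3R)-3-(TBS-oxy)-2-(TBS-oxymethyl)-2-methylcyclohexan-1-one
Conditions: TBSOTf, 2,6-lutidine, CH2Cl2, −78 → 0 °C
Reagents that add atoms: tert-butyldimethylsilyl trifluoromethanesulfonate, CC(C)(C)[Si](C)(C)OS(=O)(=O)C(F)(F)F
Why: Silyl triflate silylation with a non-nucleophilic base covers both the primary and the hindered secondary hydroxyl and removes any retro-aldol pathway from the later base steps.

Step 4
Reactants: 4 (2S,3R)-3-(TBS-oxy)-2-(TBS-oxymethyl)-2-methylcyclohexan-1-one
Product: 5 (2S,3R,6RS)-3-(TBS-oxy)-2-(TBS-oxymethyl)-2,6-dimethylcyclohexan-1-one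
Conditions: LiN(i-Pr)2, THF, −78 °C; MeI, −78 → −20 °C
Reagents that add atoms: iodomethane, CI
Why: Kinetic lithium enolate alkylation; C4 is quaternary, so the enolate can form only toward C10, and the configuration of the new C10 centre is irrelevant because it becomes sp2 in the next step.

Step 5
Reactants: 5 (2S,3R,6RS)-3-(TBS-oxy)-2-(TBS-oxymethyl)-2,6-dimethylcyclohexan-1-one
Product: 6 (5R,6S)-5-(TBS-oxy)-6-(TBS-oxymethyl)-2,6-dimethylcyclohex-1-en-1-yl trifluoromethanesulfonate
Conditions: KN(SiMe3)2, THF, −78 → −20 °C; PhNTf2, −78 °C → rt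
Reagents that add atoms: N-phenylbis(trifluoromethanesulfonimide), O=S(=O)(N(c1ccccc1)S(=O)(=O)C(F)(F)F)C(F)(F)F
Why: Enolate O-triflation; C10 is the only enolisable position, so the tetrasubstituted C5=C10 enol triflate should form as one regioisomer from both C10 epimers, as is known for 2,2,6-trisubstituted cyclohexanones.

Step 6
Reactants: 6 (5R,6S)-5-(TBS-oxy)-6-(TBS-oxymethyl)-2,6-dimethylcyclohex-1-en-1-yl trifluoromethanesulfonate; 7 tributyl(1-ethoxyvinyl)stannane
Product: 8 (3S,4R)-4-(TBS-oxy)-3-(TBS-oxymethyl)-2-(1-ethoxyethenyl)-1,3-dimethylcyclohex-1-ene (ring A 2-ethoxydiene)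
Conditions: Pd(PPh3)4 (10 mol %), CuCl, LiCl, DMSO, 60 °C; work-up on Et3N-deactivated silica
Reagents that add atoms: none
Why: Copper-accelerated Stille coupling, in which the hindered enol triflate adds oxidatively to zerovalent palladium, the 1-ethoxyvinyl group passes from tin via copper to palladium and reductive elimination gives the diene, as established for 2,6,6-trisubstituted cyclohexenyl triflates.

Step 7
Reactants: 8 ring A 2-ethoxydiene; 9 methyl but-2-ynoate
Product: 10 methyl (3R,4S,10S)-3α,19-bis(TBS-oxy)-6-ethoxy-12,13,14,15,16-pentanorlabda-5,8-dien-11-oate (ring B 1,4-cyclohexadiene: C5=C6 enol ether, C8=C9 enoate, 10β-methyl)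
Conditions: 9 (8 equiv), toluene, 2,6-di-tert-butyl-4-methylpyridine (10 mol %), BHT, base-washed sealed tube, 140 °C
Reagents that add atoms: none
Why: A concerted but asynchronous normal-demand [4+2] cycloaddition between the electron-rich 2-ethoxydiene and the alkynoate, of the same type as the known additions of 2-alkoxydienes to alkynoates and of 2,6,6-trisubstituted 1-vinylcyclohexenes to acetylenic esters. Ring B (six-membered) closes by the cycloaddition itself: the unhindered C7 terminus, which has the largest HOMO coefficient because it flanks the ethoxy carbon, bonds to the β-carbon of the ynoate (C8, carrying the methyl), and C10 bonds to the ester-bearing C9, so the ethoxy group and the two alkyl groups on C10 direct to the same regioisomer. The only new stereocentre is C10, and it is controlled by the quaternary C4: in the reactive s-cis diene the ethoxy group eclipses the pseudoequatorial substituent on C4, which should therefore be the small methyl, and the trans-vicinal silyloxy groups prefer to be diaxial, so the CH2OTBS group stands pseudoaxial on the β face and the alkyne adds to the α face of C10, leaving C20 β. The step needs this face selectivity and the stated regiochemistry, both secured by the substrate, and it needs the enol ether to survive, for which the hindered pyridine base and acid-free glassware are used. The quaternary C10 of the 1,4-cyclohexadiene rules out aromatisation, and excess dienophile with heating compensates for the tetrasubstituted diene terminus.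

Step 8
Reactants: 10 methyl 3α,19-bis(TBS-oxy)-6-ethoxy-12,13,14,15,16-pentanorlabda-5,8-dien-11-oate
Product: 12 11-hydroxy-3α,19-bis(TBS-oxy)-12,13,14,15,16-pentanor-5α-labd-8-en-6-one, via dienol ether alcohol 11 (not isolated)
Conditions: i-Bu2AlH, CH2Cl2, −78 → 0 °C; aq. potassium sodium tartrate; then 5% aq. oxalic acid, THF, rt
Reagents that add atoms: water, O
Why: Hydride reduction of the hindered conjugated ester to the C11 allylic alcohol leaves the enol ether untouched; mild aqueous acid then protonates C5 on the α face, away from the axial C19 and C20 groups, and hydrolyses the oxocarbenium ion to the trans-fused C6 ketone, and reducing the ester first avoids a vinylogous β-keto ester whose C7 protons would invite alkene migration.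

Step 9
Reactants: 12 11-hydroxy-3α,19-bis(TBS-oxy)-12,13,14,15,16-pentanor-5α-labd-8-en-6-one
Product: 13 3α,19-bis(TBS-oxy)-12,13,14,15,16-pentanor-5α-labd-8-ene-6β,11-diol
Conditions: NaBH4, MeOH/THF, −20 → 0 °C
Reagents that add atoms: none
Why: Borohydride reduction of the C6 ketone; the β face is blocked by the syn-axial C20 methyl and C19 silyloxymethyl groups, so hydride should enter from the α face and give the axial 6β-alcohol.

Step 10
Reactants: 13 3α,19-bis(TBS-oxy)-12,13,14,15,16-pentanor-5α-labd-8-ene-6β,11-diol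
Product: 14 11-bromo-3α,19-bis(TBS-oxy)-12,13,14,15,16-pentanor-5α-labd-8-en-6β-ol
Conditions: CBr4, PPh3, 2,6-lutidine, CH2Cl2, −20 → 0 °C; used crude
Reagents that add atoms: carbon tetrabromide, BrC(Br)(Br)Br
Why: Appel bromination selects the primary allylic hydroxyl over the 6β-hydroxyl, which is shielded by two 1,3-diaxial groups, and the SN2 displacement of the oxyphosphonium group leaves the alkene in place.

Step 11
Reactants: 14 11-bromo-3α,19-bis(TBS-oxy)-12,13,14,15,16-pentanor-5α-labd-8-en-6β-ol; 15 tert-butyl acetoacetate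
Product: 17 tert-butyl 6β-hydroxy-13-oxo-3α,19-bis(TBS-oxy)-16-norlabd-8-en-15-oate, via sodium lithium dianion 16 (not isolated)
Conditions: 15 (3 equiv), NaH then n-BuLi, THF, 0 °C; add 14, 0 °C; aq. NH4Cl
Reagents that add atoms: none
Why: Acetoacetate dianion γ-alkylation, in which the more nucleophilic terminal carbon displaces the primary allylic bromide by SN2 to form C11–C12 (the known way from drimenyl-type bromides to labdanes); the excess dianion covers the free 6-hydroxyl, whose alkoxide cannot cyclise onto C11 because the bridged ether would need a bridgehead alkene.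

Step 12
Reactants: 17 tert-butyl 6β-hydroxy-13-oxo-3α,19-bis(TBS-oxy)-16-norlabd-8-en-15-oate
Product: 18 tert-butyl (13Z)-13-(diethoxyphosphoryloxy)-6β-hydroxy-3α,19-bis(TBS-oxy)-16-norlabda-8,13-dien-15-oate
Conditions: NaH (1.05 equiv), Et2O, 0 °C; ClP(O)(OEt)2, 0 °C
Reagents that add atoms: diethyl chlorophosphate, CCOP(=O)(Cl)OCC
Why: O-phosphorylation of the chelated sodium enolate of the β-keto ester gives the Z-enol phosphate (phosphate cis to the ester), and one equivalent of base deprotonates only the far more acidic β-keto ester, not the hindered alcohol.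

Step 13
Reactants: 18 tert-butyl (13Z)-13-(diethoxyphosphoryloxy)-6β-hydroxy-3α,19-bis(TBS-oxy)-16-norlabda-8,13-dien-15-oate
Product: 19 tert-butyl (13E)-6β-hydroxy-3α,19-bis(TBS-oxy)labda-8,13-dien-15-oate
Conditions: Me2CuLi (from MeLi and CuI, 4 equiv), Et2O, −78 → −45 °C; aq. NH4Cl
Reagents that add atoms: lithium dimethylcuprate, [Li+].C[Cu-]C (made from methyllithium, [Li]C)
Why: Cuprate substitution of the enol phosphate (addition–elimination with retention) puts the C16 methyl cis to the ester, so the C13=C14 alkene is E; the excess cuprate allows for the free hydroxyl.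

Step 14
Reactants: 19 tert-butyl (13E)-6β-hydroxy-3α,19-bis(TBS-oxy)labda-8,13-dien-15-oate
Product: 20 tert-butyl (13E)-3α,6β,19-trihydroxylabda-8,13-dien-15-oate
Conditions: HF·pyridine, pyridine, THF, 0 °C → rt
Reagents that add atoms: none
Why: Fluoride-driven cleavage of both Si–O bonds under buffered HF should leave the tert-butyl ester, the enoate and the tetrasubstituted alkene untouched.

Step 15
Reactants: 20 tert-butyl (13E)-3α,6β,19-trihydroxylabda-8,13-dien-15-oate
Product: 21 tert-butyl (13E)-6β-hydroxy-3α,19-bis(3-methylbutanoyloxy)labda-8,13-dien-15-oate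
Conditions: 3-methylbutanoic anhydride (2.5 equiv), Et3N, DMAP (cat.), CH2Cl2, 0 °C → rt
Reagents that add atoms: 3-methylbutanoic anhydride, CC(C)CC(=O)OC(=O)CC(C)C
Why: DMAP-catalysed acylation esterifies the primary C19 and the axial 3α hydroxyl, whereas the 6β-hydroxyl, held 1,3-diaxial to both the C20 methyl and the C19 acyloxymethyl group, should not react at room temperature.

Step 16
Reactants: 21 tert-butyl (13E)-6β-hydroxy-3α,19-bis(3-methylbutanoyloxy)labda-8,13-dien-15-oate
Product: 22 (13E)-6β-hydroxy-3α,19-bis(3-methylbutanoyloxy)labda-8,13-dien-15-oic acid, (3R,4S,5R,6R,10S), CNP0333611.1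
Conditions: CF3CO2H/CH2Cl2 (1:5), 0 °C
Reagents that add atoms: none
Why: Acidolysis of the tert-butyl ester by alkyl–oxygen cleavage through the tert-butyl cation frees the acid and should leave the two isovalerates, the secondary alcohol and the C8=C9 alkene (already the most substituted position) unchanged.

Compound list
1 | 2-methylcyclohexane-1,3-dione | CC1C(=O)CCCC1=O | starting material
2 | 2-(hydroxymethyl)-2-methylcyclohexane-1,3-dione | CC1(CO)C(=O)CCCC1=O | intermediate
3 | (2S,3R)-3-hydroxy-2-(hydroxymethyl)-2-methylcyclohexan-1-one | C1CC[C@@H](O)[C@](C)(CO)C1=O | intermediate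
4 | (2S,3R)-3-(TBS-oxy)-2-(TBS-oxymethyl)-2-methylcyclohexan-1-one | C1CC[C@@H](O[Si](C)(C)C(C)(C)C)[C@](C)(CO[Si](C)(C)C(C)(C)C)C1=O | intermediate
5 | (2S,3R,6RS)-3-(TBS-oxy)-2-(TBS-oxymethyl)-2,6-dimethylcyclohexan-1-one | CC1CC[C@@H](O[Si](C)(C)C(C)(C)C)[C@](C)(CO[Si](C)(C)C(C)(C)C)C1=O | intermediate
6 | (5R,6S)-5-(TBS-oxy)-6-(TBS-oxymethyl)-2,6-dimethylcyclohex-1-en-1-yl trifluoromethanesulfonate | CC=1CC[C@@H](O[Si](C)(C)C(C)(C)C)[C@](C)(CO[Si](C)(C)C(C)(C)C)C=1OS(=O)(=O)C(F)(F)F | intermediate
7 | tributyl(1-ethoxyvinyl)stannane | C=C(OCC)[Sn](CCCC)(CCCC)CCCC | starting material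
8 | (3S,4R)-4-(TBS-oxy)-3-(TBS-oxymethyl)-2-(1-ethoxyethenyl)-1,3-dimethylcyclohex-1-ene (ring A 2-ethoxydiene) | CC=1CC[C@@H](O[Si](C)(C)C(C)(C)C)[C@](C)(CO[Si](C)(C)C(C)(C)C)C=1C(=C)OCC | intermediate
9 | methyl but-2-ynoate | CC#CC(=O)OC | starting material
10 | methyl (3R,4S,10S)-3α,19-bis(TBS-oxy)-6-ethoxy-12,13,14,15,16-pentanorlabda-5,8-dien-11-oate | CC1=C(C(=O)OC)[C@@]2(C)CC[C@@H](O[Si](C)(C)C(C)(C)C)[C@](C)(CO[Si](C)(C)C(C)(C)C)C2=C(OCC)C1 | intermediate
11 | 3α,19-bis(TBS-oxy)-6-ethoxy-12,13,14,15,16-pentanorlabda-5,8-dien-11-ol (dienol ether alcohol) | CC1=C(CO)[C@@]2(C)CC[C@@H](O[Si](C)(C)C(C)(C)C)[C@](C)(CO[Si](C)(C)C(C)(C)C)C2=C(OCC)C1 | intermediate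
12 | 11-hydroxy-3α,19-bis(TBS-oxy)-12,13,14,15,16-pentanor-5α-labd-8-en-6-one | CC1=C(CO)[C@@]2(C)CC[C@@H](O[Si](C)(C)C(C)(C)C)[C@](C)(CO[Si](C)(C)C(C)(C)C)[C@@H]2C(=O)C1 | intermediate
13 | 3α,19-bis(TBS-oxy)-12,13,14,15,16-pentanor-5α-labd-8-ene-6β,11-diol | CC1=C(CO)[C@@]2(C)CC[C@@H](O[Si](C)(C)C(C)(C)C)[C@](C)(CO[Si](C)(C)C(C)(C)C)[C@@H]2[C@H](O)C1 | intermediate
14 | 11-bromo-3α,19-bis(TBS-oxy)-12,13,14,15,16-pentanor-5α-labd-8-en-6β-ol | CC1=C(CBr)[C@@]2(C)CC[C@@H](O[Si](C)(C)C(C)(C)C)[C@](C)(CO[Si](C)(C)C(C)(C)C)[C@@H]2[C@H](O)C1 | intermediate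
15 | tert-butyl acetoacetate | CC(=O)CC(=O)OC(C)(C)C | starting material
16 | sodium lithium dianion of tert-butyl acetoacetate | C=C([O-])C=C([O-])OC(C)(C)C.[Na+].[Li+] | intermediate
17 | tert-butyl 6β-hydroxy-13-oxo-3α,19-bis(TBS-oxy)-16-norlabd-8-en-15-oate | CC1=C(CCC(=O)CC(=O)OC(C)(C)C)[C@@]2(C)CC[C@@H](O[Si](C)(C)C(C)(C)C)[C@](C)(CO[Si](C)(C)C(C)(C)C)[C@@H]2[C@H](O)C1 | intermediate
18 | tert-butyl (13Z)-13-(diethoxyphosphoryloxy)-6β-hydroxy-3α,19-bis(TBS-oxy)-16-norlabda-8,13-dien-15-oate | CC1=C(CC/C(OP(=O)(OCC)OCC)=C/C(=O)OC(C)(C)C)[C@@]2(C)CC[C@@H](O[Si](C)(C)C(C)(C)C)[C@](C)(CO[Si](C)(C)C(C)(C)C)[C@@H]2[C@H](O)C1 | intermediate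
19 | tert-butyl (13E)-6β-hydroxy-3α,19-bis(TBS-oxy)labda-8,13-dien-15-oate | CC1=C(CC/C(C)=C/C(=O)OC(C)(C)C)[C@@]2(C)CC[C@@H](O[Si](C)(C)C(C)(C)C)[C@](C)(CO[Si](C)(C)C(C)(C)C)[C@@H]2[C@H](O)C1 | intermediate
20 | tert-butyl (13E)-3α,6β,19-trihydroxylabda-8,13-dien-15-oate | CC1=C(CC/C(C)=C/C(=O)OC(C)(C)C)[C@@]2(C)CC[C@@H](O)[C@](C)(CO)[C@@H]2[C@H](O)C1 | intermediate
21 | tert-butyl (13E)-6β-hydroxy-3α,19-bis(3-methylbutanoyloxy)labda-8,13-dien-15-oate | CC1=C(CC/C(C)=C/C(=O)OC(C)(C)C)[C@@]2(C)CC[C@@H](OC(=O)CC(C)C)[C@](C)(COC(=O)CC(C)C)[C@@H]2[C@H](O)C1 | intermediate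
22 | (13E)-6β-hydroxy-3α,19-bis(3-methylbutanoyloxy)labda-8,13-dien-15-oic acid, (3R,4S,5R,6R,10S) | CC1=C(CC/C(C)=C/C(=O)O)[C@@]2(C)CC[C@@H](OC(=O)CC(C)C)[C@](C)(COC(=O)CC(C)C)[C@@H]2[C@H](O)C1 | target

Total step count: 16. Longest linear sequence: 16 steps (1 → 22); compounds 7, 9 and 15 are purchased.

Steps most likely to fail

Step 7. The cycloaddition at the tetrasubstituted C10 terminus may be too slow, so that a thermal 1,5-hydrogen shift from C20 or hydrolysis of the diene competes, or the two faces of C10 may not be discriminated well enough. The fallback is a stepwise anionic annulation that sets out from 8 and returns at 13. Dilute aqueous acid would convert 8 into the methyl ketone 1-[(5R,6S)-5-(TBS-oxy)-6-(TBS-oxymethyl)-2,6-dimethylcyclohex-1-en-1-yl]ethan-1-one F1. LiN(i-Pr)2 at −78 °C would give the cross-conjugated lithium dienolate F2, which with 9 should undergo a sequential double Michael addition (C7 to C8, then the allenoate carbon C9 to C10). Protonation of the resulting C6 enolate at C5 from the α face would give the 6-keto ester, methyl 3α,19-bis(TBS-oxy)-6-oxo-12,13,14,15,16-pentanor-5α-labd-8-en-11-oate F3. NaBH4/CeCl3 would reduce the ketone from the α face to the 6β-hydroxy ester F4, and i-Bu2AlH would reduce the ester to diol 13.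

Step 2. The enzyme may discriminate the enantiotopic carbonyls or the carbonyl faces incompletely, or reduce the product further. The fallback sets out from 2 and returns at 3. A hydroxyl-directed reduction with Me4NBH(OAc)3 in MeCN/AcOH would deliver hydride intramolecularly from the face that carries the hydroxymethyl group and so give the racemic trans hydroxy ketone rac-(2S*,3R*)-3-hydroxy-2-(hydroxymethyl)-2-methylcyclohexan-1-one F5. A lipase-catalysed transesterification with vinyl acetate, the lipase chosen by screening, would acetylate the primary hydroxyl of the unwanted enantiomer to [(1R,2S)-2-hydroxy-1-methyl-6-oxocyclohexyl]methyl acetate F6. The unreacted (2S,3R) enantiomer is compound 3 and would be separated by chromatography.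

Step 6. Oxidative addition and transmetalation at the doubly hindered tetrasubstituted triflate may be slow, so that reduction or hydrolysis of the triflate and protodestannylation take over. The fallback sets out from 5 and returns at 8. Addition of 1-ethoxyvinyllithium (ethyl vinyl ether, t-BuLi, with CeCl3 to suppress enolisation) to the ketone would give the tertiary allylic alcohol 1-(1-ethoxyethenyl)-3-(TBS-oxy)-2-(TBS-oxymethyl)-2,6-dimethylcyclohexan-1-ol F7. Because C4 is quaternary and the ethoxyvinyl carbon attached to the carbinol carries no hydrogen, dehydration of the C5 carbinol with the Burgess reagent can only remove the C10 hydrogen and would give diene 8.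

Further compounds
F1 | step 7 | 1-[(5R,6S)-5-(TBS-oxy)-6-(TBS-oxymethyl)-2,6-dimethylcyclohex-1-en-1-yl]ethan-1-one | CC=1CC[C@@H](O[Si](C)(C)C(C)(C)C)[C@](C)(CO[Si](C)(C)C(C)(C)C)C=1C(C)=O
F2 | step 7 | lithium dienolate of F1 | CC=1CC[C@@H](O[Si](C)(C)C(C)(C)C)[C@](C)(CO[Si](C)(C)C(C)(C)C)C=1C(=C)[O-].[Li+]
F3 | step 7 | methyl 3α,19-bis(TBS-oxy)-6-oxo-12,13,14,15,16-pentanor-5α-labd-8-en-11-oate | CC1=C(C(=O)OC)[C@@]2(C)CC[C@@H](O[Si](C)(C)C(C)(C)C)[C@](C)(CO[Si](C)(C)C(C)(C)C)[C@@H]2C(=O)C1
F4 | step 7 | methyl 6β-hydroxy-3α,19-bis(TBS-oxy)-12,13,14,15,16-pentanor-5α-labd-8-en-11-oate | CC1=C(C(=O)OC)[C@@]2(C)CC[C@@H](O[Si](C)(C)C(C)(C)C)[C@](C)(CO[Si](C)(C)C(C)(C)C)[C@@H]2[C@H](O)C1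
F5 | step 2 | rac-(2S*,3R*)-3-hydroxy-2-(hydroxymethyl)-2-methylcyclohexan-1-one (both enantiomers) | C1CC[C@@H](O)[C@](C)(CO)C1=O.C1CC[C@H](O)[C@@](C)(CO)C1=O
F6 | step 2 | [(1R,2S)-2-hydroxy-1-methyl-6-oxocyclohexyl]methyl acetate | C1CC[C@H](O)[C@@](C)(COC(C)=O)C1=O
F7 | step 6 | 1-(1-ethoxyethenyl)-3-(TBS-oxy)-2-(TBS-oxymethyl)-2,6-dimethylcyclohexan-1-ol (2S,3R; mixture at C1 and C6) | CC1CC[C@@H](O[Si](C)(C)C(C)(C)C)[C@](C)(CO[Si](C)(C)C(C)(C)C)C1(O)C(=C)OCC
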